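**Plan**

- Ring numbering used throughout, also for open-chain intermediates: C1 is the stereocentre carrying the 6-methylhepta-1,5-dien-2-yl group, followed by C2, C3=C4 (CH2OH on C4), C7=C8 (CH3 on C8), C11=C12 (CH3 on C12), C13 and C14.
- Retrosynthesis: after O–H unmasking, the ring is opened at C11=C12 (reductive carbonyl coupling). The chain is then cut at C3=C4 (phosphonate olefination), C4–C5 (phosphonoacetate alkylation), C6–C7 and C8–C9 (carbocupration of propyne, oxirane opening), and at the CH2–CH2 bond of the side chain (allylic alkylation with prenyl bromide).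
- Enabling feature: C12–C13–C14–C1–C2–C3, with the C12 methyl and the C1 alkenyl branch, is the six-membered ring of (R)-limonene opened at its endocyclic double bond. Glycol cleavage therefore delivers the C12 methyl ketone (one coupling partner) and the C3 aldehyde (olefination site) in one operation. C11=C12 has only CH2 neighbours, so both of its carbons can be carbonyl carbons without risk to C1.
- Forward: fragment A (C12 to C3 with the side chain, four steps) and fragment B (C4 to C11 phosphonate, three steps) are joined at C3=C4. Four functional-group steps expose the C11 aldehyde and C12 ketone, the only ring (14-membered carbocycle) closes in the McMurry step, and desilylation finishes.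
- Stereochemistry: C1 is C4 of (R)-limonene and is never touched. The C3=C4 geometry (ester, later CH2OH, trans to C2) comes from the Horner–Wadsworth–Emmons step, C7=C8 (C6 cis to C9) from syn-carbocupration, and C11=C12 (E) from the ring closure.

Key step: step 13

Remark: the commercial cis/trans mixture of (+)-limonene 1,2-oxide, the epoxide of (R)-limonene, is taken as the chiral-pool entry, because both diastereomers should converge in step 1 and the two carbinol centres made there are destroyed in step 4.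

**Route**

Step 1
Reactants: 1 (+)-limonene 1,2-oxide, (4R)-1-methyl-4-(prop-1-en-2-yl)-7-oxabicyclo[4.1.0]heptane, cis/trans mixture
Product: 2 (1S,2S,4R)-1-methyl-4-(prop-1-en-2-yl)cyclohexane-1,2-diol
Conditions: 1% aq. H2SO4, THF, 0 °C → rt
Reagents that add atoms: water, O
Why: Acid-catalysed epoxide hydrolysis follows trans-diaxial opening (Fürst–Plattner rule), the cis epoxide being attacked at the methyl-bearing carbon and the trans epoxide at the CH carbon, so both should give the same trans-diol while the isopropenyl group and the stereocentre are not involved.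

Step 2
Reactants: 2 (1S,2S,4R)-1-methyl-4-(prop-1-en-2-yl)cyclohexane-1,2-diol
Product: 3 (3aS,5R,7aS)-2,2,7a-trimethyl-5-(prop-1-en-2-yl)hexahydro-1,3-benzodioxole (trans-fused acetonide)
Conditions: 2-methoxypropene, PPTS (cat.), CH2Cl2, 0 °C → rt
Reagents that add atoms: 2-methoxypropene, COC(C)=C
Why: Acetonide formation from an enol ether under kinetic control should succeed because the monocyclic diol can flip to the chair with both hydroxyls equatorial, from which a trans-fused dioxolane closes as it does for trans-cyclohexane-1,2-diol, the consumption of the enol ether paying for the conformational cost.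

Step 3
Reactants: 3 (3aS,5R,7aS)-2,2,7a-trimethyl-5-(prop-1-en-2-yl)hexahydro-1,3-benzodioxole; 4 1-bromo-3-methylbut-2-ene (prenyl bromide)
Product: 6 (3aS,5R,7aS)-2,2,7a-trimethyl-5-(6-methylhepta-1,5-dien-2-yl)hexahydro-1,3-benzodioxole, via allyllithium 5 (not isolated)
Conditions: n-BuLi, TMEDA, hexane, rt; then 4, THF, −78 → 0 °C
Reagents that add atoms: none
Why: Allylic lithiation of a 2-substituted propene takes place at the methyl group, as known for limonene itself, and the resulting 2-substituted allyllithium should be alkylated by the primary allylic bromide at its CH2Br carbon (SN2), leaving the adjacent stereocentre untouched.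

Step 4
Reactants: 6 (3aS,5R,7aS)-2,2,7a-trimethyl-5-(6-methylhepta-1,5-dien-2-yl)hexahydro-1,3-benzodioxole
Product: 8 (3R)-3-(6-methylhepta-1,5-dien-2-yl)-6-oxoheptanal, via diol 7 (not isolated)
Conditions: H5IO6, THF/H2O, 0 °C → rt
Reagents that add atoms: none
Why: Aqueous periodic acid should hydrolyse the strained trans-fused acetonide and cleave the liberated 1,2-diol through a cyclic periodate ester (Malaprade glycol cleavage) to the methyl ketone and the aldehyde, under conditions that isolated tri- and 1,1-disubstituted alkenes tolerate.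

Step 5
Reactants: 9 2-(2-bromoethyl)-1,3-dioxolane; 10 propyne; 11 ethylene oxide (oxirane)
Product: 15 (3Z)-6-(1,3-dioxolan-2-yl)-4-methylhex-3-en-1-ol, via Grignard reagent 12 (not isolated), via alkylcopper 13 (not isolated), via alkenylcopper 14 (not isolated)
Conditions: Mg, THF, 25–30 °C; CuBr·SMe2, Et2O/Me2S, −45 °C; 10, −25 °C; LiC≡C-n-Bu (from 1-hexyne and n-BuLi), HMPA, 11, −78 → −20 °C; aq. NH4Cl
Reagents that add atoms: none
Why: In the Normant carbocupration the alkylcopper–MgBr2 reagent adds syn across propyne with copper on the terminal carbon, and the alkenylcopper, activated as a mixed alkynyl cuprate, opens oxirane with retention, so the hydroxyethyl chain and the dioxolanylethyl chain should end up cis (Z).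

Step 6
Reactants: 15 (3Z)-6-(1,3-dioxolan-2-yl)-4-methylhex-3-en-1-ol
Product: 16 2-[(3Z)-6-iodo-3-methylhex-3-en-1-yl]-1,3-dioxolane
Conditions: I2, PPh3, imidazole, CH2Cl2, 0 °C → rt
Reagents that add atoms: iodine, II
Why: Appel-type iodination converts the primary alcohol by SN2 displacement of the alkoxyphosphonium group, imidazole keeping the medium non-acidic for the dioxolane and the alkene geometry being unaffected.

Step 7
Reactants: 16 2-[(3Z)-6-iodo-3-methylhex-3-en-1-yl]-1,3-dioxolane; 17 triethyl phosphonoacetate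
Product: 19 ethyl (5Z)-2-(diethoxyphosphoryl)-8-(1,3-dioxolan-2-yl)-6-methyloct-5-enoate (racemic at C2), via sodium phosphonoacetate 18 (not isolated)
Conditions: NaH, 17 (2.5 equiv), DMF, 0 → 55 °C
Reagents that add atoms: none
Why: C-Alkylation of the stabilised phosphonoacetate anion by a primary iodide (SN2) is standard, an excess of the anion holding back dialkylation, and the racemic centre formed becomes sp2 in the next step.

Step 8
Reactants: 8 (3R)-3-(6-methylhepta-1,5-dien-2-yl)-6-oxoheptanal; 19 ethyl (5Z)-2-(diethoxyphosphoryl)-8-(1,3-dioxolan-2-yl)-6-methyloct-5-enoate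
Product: 21 ethyl (2E,5R)-2-[(3Z)-6-(1,3-dioxolan-2-yl)-4-methylhex-3-en-1-yl]-5-(6-methylhepta-1,5-dien-2-yl)-8-oxonon-2-enoate, via sodium phosphonate 20 (not isolated)
Conditions: 19 (1.2 equiv), NaH (1.1 equiv), THF, 0 °C; then 8, 0 °C → rt
Reagents that add atoms: none
Why: In this Horner–Wadsworth–Emmons olefination the α-branched stabilised anion should attack only the aldehyde, the methyl ketone being far less electrophilic, and reversible adduct formation should favour the trisubstituted (E)-enoate with the ester trans to C2, any (Z)-isomer being removed by chromatography.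

Step 9
Reactants: 21 ethyl (2E,5R)-2-[(3Z)-6-(1,3-dioxolan-2-yl)-4-methylhex-3-en-1-yl]-5-(6-methylhepta-1,5-dien-2-yl)-8-oxonon-2-enoate
Product: 22 (2E,5R)-2-[(3Z)-6-(1,3-dioxolan-2-yl)-4-methylhex-3-en-1-yl]-5-(6-methylhepta-1,5-dien-2-yl)non-2-ene-1,8-diol (both C8 epimers)
Conditions: i-Bu2AlH (4 equiv), CH2Cl2, −78 → 0 °C; aq. KNaC4H4O6
Reagents that add atoms: none
Why: Hydride 1,2-reduction turns the conjugated ester into the allylic alcohol and, deliberately, the ketone into a secondary alcohol whose configuration is irrelevant because it is reoxidised in step 11, while the dioxolane and the alkenes are inert.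

Step 10
Reactants: 22 (2E,5R)-2-[(3Z)-6-(1,3-dioxolan-2-yl)-4-methylhex-3-en-1-yl]-5-(6-methylhepta-1,5-dien-2-yl)non-2-ene-1,8-diol
Product: 23 (5R,7E)-9-[(tert-butyldiphenylsilyl)oxy]-8-[(3Z)-6-(1,3-dioxolan-2-yl)-4-methylhex-3-en-1-yl]-5-(6-methylhepta-1,5-dien-2-yl)non-7-en-2-ol (both C2 epimers)
Conditions: TBDPSCl (1.05 equiv), imidazole, CH2Cl2, 0 °C
Reagents that add atoms: tert-butyl(chloro)diphenylsilane (TBDPSCl), CC(C)(C)[Si](Cl)(c1ccccc1)c1ccccc1
Why: Silylation with a bulky chlorosilane should discriminate on steric grounds between the primary allylic hydroxyl and the secondary one.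

Step 11
Reactants: 23 (5R,7E)-9-[(tert-butyldiphenylsilyl)oxy]-8-[(3Z)-6-(1,3-dioxolan-2-yl)-4-methylhex-3-en-1-yl]-5-(6-methylhepta-1,5-dien-2-yl)non-7-en-2-ol
Product: 24 (5R,7E)-9-[(tert-butyldiphenylsilyl)oxy]-8-[(3Z)-6-(1,3-dioxolan-2-yl)-4-methylhex-3-en-1-yl]-5-(6-methylhepta-1,5-dien-2-yl)non-7-en-2-one
Conditions: Dess–Martin periodinane, CH2Cl2, 0 °C → rt
Reagents that add atoms: none
Why: Dess–Martin oxidation converts the secondary alcohol into the C12 methyl ketone under near-neutral conditions that the dioxolane, the allylic silyl ether and the alkenes tolerate.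

Step 12
Reactants: 24 (5R,7E)-9-[(tert-butyldiphenylsilyl)oxy]-8-[(3Z)-6-(1,3-dioxolan-2-yl)-4-methylhex-3-en-1-yl]-5-(6-methylhepta-1,5-dien-2-yl)non-7-en-2-one
Product: 25 (4Z,8E,11R)-8-[(tert-butyldiphenylsilyl)oxymethyl]-4-methyl-11-(6-methylhepta-1,5-dien-2-yl)-14-oxopentadeca-4,8-dienal (C11 aldehyde, C12 methyl ketone)
Conditions: 1 M aq. HCl, THF, rt
Reagents that add atoms: water, O
Why: Acid-catalysed acetal hydrolysis frees the C11 aldehyde, the tert-butyldiphenylsilyl ether being stable to dilute aqueous acid and neither carbonyl having an epimerisable or conjugating neighbour.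

Step 13
Reactants: 25 (4Z,8E,11R)-8-[(tert-butyldiphenylsilyl)oxymethyl]-4-methyl-11-(6-methylhepta-1,5-dien-2-yl)-14-oxopentadeca-4,8-dienal
Product: 27 (1R,3E,7Z,11E)-4-[(tert-butyldiphenylsilyl)oxymethyl]-8,12-dimethyl-1-(6-methylhepta-1,5-dien-2-yl)cyclotetradeca-3,7,11-triene, via titanium diolate 26 (not isolated)
Conditions: TiCl3(DME)1.5, Zn–Cu couple, DME, reflux; 25 added by syringe pump over ca. 30 h (final ca. 0.005 M)
Reagents that add atoms: none
Why: Low-valent (formally zerovalent) titanium made from TiCl3(DME)1.5 and the Zn–Cu couple transfers single electrons to the C11 aldehyde and the C12 methyl ketone, the two ketyl radicals couple on the metal to the titanium 1,2-diolate 26, and at reflux both oxygens pass to titanium to leave the C11=C12 double bond (McMurry coupling). The closest known reaction type is the intramolecular McMurry coupling of open-chain isoprenoid keto-aldehydes to 14-membered cembrane-type rings containing a trisubstituted ring olefin. The single ring, the 14-membered carbocycle, closes by end-to-end carbon–carbon coupling of the 1,14-dicarbonyl chain, both carbonyl carbons ending inside the ring. No stereocentre is created, and C1, which is gamma to the ketone and remote from the aldehyde, cannot epimerise. The step needs cyclisation over oligomerisation, which slow addition to an excess of the titanium reagent and the cis disposition of the ring carbons at C3=C4 and C7=C8 should secure, and it needs E geometry at C11=C12, which should be favoured because deoxygenation of the diolate is not stereospecific and the (E)-trisubstituted olefin is the less strained one in this ring, any (Z)-isomer being removed on AgNO3-impregnated silica. The two carbonyls are the only groups reduced, the allylic oxygen being masked as a silyl ether because a free allylic alcohol would be deoxygenated.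

Step 14
Reactants: 27 (1R,3E,7Z,11E)-4-[(tert-butyldiphenylsilyl)oxymethyl]-8,12-dimethyl-1-(6-methylhepta-1,5-dien-2-yl)cyclotetradeca-3,7,11-triene
Product: 28 (1R,3E,7Z,11E)-4-(hydroxymethyl)-8,12-dimethyl-1-(6-methylhepta-1,5-dien-2-yl)cyclotetradeca-3,7,11-triene (CNP0217603.1)
Conditions: Bu4NF, THF, 0 °C → rt
Reagents that add atoms: none
Why: Fluoride-induced Si–O cleavage, driven by the strong Si–F bond, should release the primary allylic alcohol without touching the four alkenes or C1.

**Compound list**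

1 | (+)-limonene 1,2-oxide, (4R)-1-methyl-4-(prop-1-en-2-yl)-7-oxabicyclo[4.1.0]heptane, cis/trans mixture | C=C(C)[C@H]1CC2OC2(C)CC1 | starting material
2 | (1S,2S,4R)-1-methyl-4-(prop-1-en-2-yl)cyclohexane-1,2-diol | C=C(C)[C@H]1C[C@H](O)[C@@](C)(O)CC1 | intermediate
3 | (3aS,5R,7aS)-2,2,7a-trimethyl-5-(prop-1-en-2-yl)hexahydro-1,3-benzodioxole | C=C(C)[C@H]1C[C@@H]2OC(C)(C)O[C@@]2(C)CC1 | intermediate
4 | 1-bromo-3-methylbut-2-ene | CC(C)=CCBr | starting material
5 | allyllithium from 3, lithiated at the isopropenyl methyl (not isolated) | [Li]CC(=C)[C@H]1C[C@@H]2OC(C)(C)O[C@@]2(C)CC1 | intermediate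
6 | (3aS,5R,7aS)-2,2,7a-trimethyl-5-(6-methylhepta-1,5-dien-2-yl)hexahydro-1,3-benzodioxole | C=C(CCC=C(C)C)[C@H]1C[C@@H]2OC(C)(C)O[C@@]2(C)CC1 | intermediate
7 | (1S,2S,4R)-1-methyl-4-(6-methylhepta-1,5-dien-2-yl)cyclohexane-1,2-diol (not isolated) | C=C(CCC=C(C)C)[C@H]1C[C@H](O)[C@@](C)(O)CC1 | intermediate
8 | (3R)-3-(6-methylhepta-1,5-dien-2-yl)-6-oxoheptanal | CC(=O)CC[C@@H](C(=C)CCC=C(C)C)CC=O | intermediate
9 | 2-(2-bromoethyl)-1,3-dioxolane | BrCCC1OCCO1 | starting material
10 | propyne | CC#C | starting material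
11 | ethylene oxide (oxirane) | C1CO1 | starting material
12 | [2-(1,3-dioxolan-2-yl)ethyl]magnesium bromide (not isolated) | Br[Mg]CCC1OCCO1 | intermediate
13 | [2-(1,3-dioxolan-2-yl)ethyl]copper, MgBr2/SMe2 complex (not isolated) | [Cu]CCC1OCCO1 | intermediate
14 | [(1Z)-4-(1,3-dioxolan-2-yl)-2-methylbut-1-en-1-yl]copper (not isolated) | [Cu]/C=C(/C)CCC1OCCO1 | intermediate
15 | (3Z)-6-(1,3-dioxolan-2-yl)-4-methylhex-3-en-1-ol | OCC/C=C(/C)CCC1OCCO1 | intermediate
16 | 2-[(3Z)-6-iodo-3-methylhex-3-en-1-yl]-1,3-dioxolane | ICC/C=C(/C)CCC1OCCO1 | intermediate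
17 | triethyl phosphonoacetate | CCOC(=O)CP(=O)(OCC)OCC | starting material
18 | sodium salt of triethyl phosphonoacetate (not isolated) | CCOC(=O)[CH-]P(=O)(OCC)OCC.[Na+] | intermediate
19 | ethyl (5Z)-2-(diethoxyphosphoryl)-8-(1,3-dioxolan-2-yl)-6-methyloct-5-enoate, racemic at C2 | CCOC(=O)C(CC/C=C(/C)CCC1OCCO1)P(=O)(OCC)OCC | intermediate
20 | sodium salt of 19 (not isolated) | CCOC(=O)[C-](CC/C=C(/C)CCC1OCCO1)P(=O)(OCC)OCC.[Na+] | intermediate
21 | ethyl (2E,5R)-2-[(3Z)-6-(1,3-dioxolan-2-yl)-4-methylhex-3-en-1-yl]-5-(6-methylhepta-1,5-dien-2-yl)-8-oxonon-2-enoate | CC(=O)CC[C@@H](C(=C)CCC=C(C)C)C/C=C(/C(=O)OCC)CC/C=C(/C)CCC1OCCO1 | intermediate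
22 | (2E,5R)-2-[(3Z)-6-(1,3-dioxolan-2-yl)-4-methylhex-3-en-1-yl]-5-(6-methylhepta-1,5-dien-2-yl)non-2-ene-1,8-diol, both C8 epimers | CC(O)CC[C@@H](C(=C)CCC=C(C)C)C/C=C(/CO)CC/C=C(/C)CCC1OCCO1 | intermediate
23 | (5R,7E)-9-[(tert-butyldiphenylsilyl)oxy]-8-[(3Z)-6-(1,3-dioxolan-2-yl)-4-methylhex-3-en-1-yl]-5-(6-methylhepta-1,5-dien-2-yl)non-7-en-2-ol, both C2 epimers | CC(O)CC[C@@H](C(=C)CCC=C(C)C)C/C=C(/CO[Si](c1ccccc1)(c1ccccc1)C(C)(C)C)CC/C=C(/C)CCC1OCCO1 | intermediate
24 | (5R,7E)-9-[(tert-butyldiphenylsilyl)oxy]-8-[(3Z)-6-(1,3-dioxolan-2-yl)-4-methylhex-3-en-1-yl]-5-(6-methylhepta-1,5-dien-2-yl)non-7-en-2-one | CC(=O)CC[C@@H](C(=C)CCC=C(C)C)C/C=C(/CO[Si](c1ccccc1)(c1ccccc1)C(C)(C)C)CC/C=C(/C)CCC1OCCO1 | intermediate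
25 | (4Z,8E,11R)-8-[(tert-butyldiphenylsilyl)oxymethyl]-4-methyl-11-(6-methylhepta-1,5-dien-2-yl)-14-oxopentadeca-4,8-dienal | CC(=O)CC[C@@H](C(=C)CCC=C(C)C)C/C=C(/CO[Si](c1ccccc1)(c1ccccc1)C(C)(C)C)CC/C=C(/C)CCC=O | intermediate
26 | titanium 11,12-diolate of the ring-closed pinacol, surface-bound, drawn with one titanium atom, C11/C12 configuration mixed (not isolated) | C=C(CCC=C(C)C)[C@H]1C/C=C(/CO[Si](c2ccccc2)(c2ccccc2)C(C)(C)C)CC/C=C(/C)CCC2O[Ti]OC2(C)CC1 | intermediate
27 | (1R,3E,7Z,11E)-4-[(tert-butyldiphenylsilyl)oxymethyl]-8,12-dimethyl-1-(6-methylhepta-1,5-dien-2-yl)cyclotetradeca-3,7,11-triene | C=C(CCC=C(C)C)[C@H]1C/C=C(/CO[Si](c2ccccc2)(c2ccccc2)C(C)(C)C)CC/C=C(/C)CC/C=C(\C)CC1 | intermediate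
28 | (1R,3E,7Z,11E)-4-(hydroxymethyl)-8,12-dimethyl-1-(6-methylhepta-1,5-dien-2-yl)cyclotetradeca-3,7,11-triene (CNP0217603.1) | C=C(CCC=C(C)C)[C@H]1C/C=C(/CO)CC/C=C(/C)CC/C=C(\C)CC1 | target

**Step count and risks**

Total step count: 14. Longest linear sequence: 11 steps (steps 1–4 and 8–14, from compound 1).

Steps most likely to fail:

1. Step 13. The deoxygenation of the titanium diolate is not stereospecific, so geometric control at C11=C12 may be lost, and intermolecular coupling may compete with ring closure. Fallback, from 25 to 27: the coupling is stopped at the pinacol stage (TiCl3(DME)1.5, Zn–Cu couple, DME, 25 °C, slow addition, or SmI2 in THF). This would give the macrocyclic 11,12-diols (11R,12R)-diol F1, (11S,12S)-diol F2, (11R,12S)-diol F3 and (11S,12R)-diol F4. The like-configured diols F1 and F2 are separated and converted with thiophosgene and DMAP into thionocarbonate F5 and thionocarbonate F6. Heating these with 1,3-dimethyl-2-phenyl-1,3,2-diazaphospholidine at 40 °C (Corey–Winter olefination) is a stereospecific syn elimination, and both should give only the (E)-olefin 27. The unlike diols F3 and F4 are cut back to 25 with NaIO4 and recycled.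

2. Step 8. E selectivity may erode with the α-branched phosphonate anion, and the keto-aldehyde may undergo base-induced aldol condensation before it is olefinated. Fallback, from 16 (with 8) to 21: iodide 16 alkylates ethyl (triphenylphosphoranylidene)acetate in refluxing EtOAc to give phosphonium iodide F7. Aqueous NaOH in CH2Cl2 converts it into ylide F8. A salt-free Wittig reaction of ylide F8 with 8 in toluene at 80 °C needs no added base, should touch only the aldehyde, and should give the (E)-enoate 21.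

3. Step 2. Ketalisation may be incomplete or reversible, because closure of the dioxolane has to pass through the minor chair conformer in which the methyl and the isopropenyl group are axial. Fallback, from 1 to 8, bypassing any cyclic diol derivative: H5IO6 in THF/H2O cleaves epoxide 1 directly to (3R)-3-(prop-1-en-2-yl)-6-oxoheptanal F9. Ethylene glycol and PPTS in benzene with water removal give bis-dioxolane F10. Lithiation with n-BuLi/TMEDA to allyllithium F11 and alkylation with 4 give prenylated bis-dioxolane F12. 1 M aq. HCl in THF then hydrolyses both acetals to 8.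

Further compounds
F1 | step 13 | (1R,3E,7Z,11R,12R)-4-[(tert-butyldiphenylsilyl)oxymethyl]-8,12-dimethyl-1-(6-methylhepta-1,5-dien-2-yl)cyclotetradeca-3,7-diene-11,12-diol | C=C(CCC=C(C)C)[C@H]1C/C=C(/CO[Si](c2ccccc2)(c2ccccc2)C(C)(C)C)CC/C=C(/C)CC[C@@H](O)[C@](C)(O)CC1
F2 | step 13 | (1R,3E,7Z,11S,12S)-diol, otherwise as F1 | C=C(CCC=C(C)C)[C@H]1C/C=C(/CO[Si](c2ccccc2)(c2ccccc2)C(C)(C)C)CC/C=C(/C)CC[C@H](O)[C@@](C)(O)CC1
F3 | step 13 | (1R,3E,7Z,11R,12S)-diol, otherwise as F1 | C=C(CCC=C(C)C)[C@H]1C/C=C(/CO[Si](c2ccccc2)(c2ccccc2)C(C)(C)C)CC/C=C(/C)CC[C@@H](O)[C@@](C)(O)CC1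
F4 | step 13 | (1R,3E,7Z,11S,12R)-diol, otherwise as F1 | C=C(CCC=C(C)C)[C@H]1C/C=C(/CO[Si](c2ccccc2)(c2ccccc2)C(C)(C)C)CC/C=C(/C)CC[C@H](O)[C@](C)(O)CC1
F5 | step 13 | cyclic 11,12-thionocarbonate of F1 (11R,12R) | C=C(CCC=C(C)C)[C@H]1C/C=C(/CO[Si](c2ccccc2)(c2ccccc2)C(C)(C)C)CC/C=C(/C)CC[C@H]2OC(=S)O[C@]2(C)CC1
F6 | step 13 | cyclic 11,12-thionocarbonate of F2 (11S,12S) | C=C(CCC=C(C)C)[C@H]1C/C=C(/CO[Si](c2ccccc2)(c2ccccc2)C(C)(C)C)CC/C=C(/C)CC[C@@H]2OC(=S)O[C@@]2(C)CC1
F7 | step 8 | [(5Z)-8-(1,3-dioxolan-2-yl)-1-ethoxy-6-methyl-1-oxooct-5-en-2-yl]triphenylphosphonium iodide | CCOC(=O)C(CC/C=C(/C)CCC1OCCO1)[P+](c1ccccc1)(c1ccccc1)c1ccccc1.[I-]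
F8 | step 8 | ethyl (5Z)-8-(1,3-dioxolan-2-yl)-6-methyl-2-(triphenylphosphoranylidene)oct-5-enoate | CCOC(=O)C(CC/C=C(/C)CCC1OCCO1)=P(c1ccccc1)(c1ccccc1)c1ccccc1
F9 | step 2 | (3R)-3-(prop-1-en-2-yl)-6-oxoheptanal | CC(=O)CC[C@@H](C(C)=C)CC=O
F10 | step 2 | 2-[(3R)-3-(1,3-dioxolan-2-ylmethyl)-4-methylpent-4-en-1-yl]-2-methyl-1,3-dioxolane | CC1(CC[C@@H](C(C)=C)CC2OCCO2)OCCO1
F11 | step 2 | allyllithium from F10, lithiated at the isopropenyl methyl | CC1(CC[C@@H](C(=C)C[Li])CC2OCCO2)OCCO1
F12 | step 2 | 2-[(3R)-3-(1,3-dioxolan-2-ylmethyl)-8-methyl-4-methylidenenon-7-en-1-yl]-2-methyl-1,3-dioxolane | CC1(CC[C@@H](C(=C)CCC=C(C)C)CC2OCCO2)OCCO1
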